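## Retrosynthetic overview

- Two Wittig disconnections (C11=C12 and C11′=C12′) give a C15 triol phosphonium salt, the C10 trienedial and a C15 furanoid phosphonium salt.
- The furanoid salt is made from the triol salt: the dihydrofuran ring (O5′–C8′ bond) is closed at the C15 stage by an anodic selenium π-acid-catalysed dehydrative 1,3-transposition (formal syn SN2′), which relays C6 to C8′.
- The triol salt comes from (S)-abscisic acid: 2Z to 2E photoisomerisation, hydroxyl-directed epoxidation and reductive opening (C5–OH), hydroxyl-directed ketone reduction (C3–OH), then CO2H to CH2PPh3+.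
- Ring order: both cyclohexane rings are bought in abscisic acid, whose single stereocentre (C6) controls C5, C3 and C8′; the dihydrofuran is the only ring made, and it is made last among the rings.

Assumption: (S)-(+)-abscisic acid (bulk fermentation product) and (2E,4E,6E)-2,7-dimethylocta-2,4,6-trienedial are bought; positions are given in carotenoid numbering (ring C1–C6, chain C7–C15, primes for the furanoid half).

## Route

Step 1
Reactants: 1 (S)-(+)-abscisic acid, (2Z,4E)-5-[(1S)-1-hydroxy-2,6,6-trimethyl-4-oxocyclohex-2-en-1-yl]-3-methylpenta-2,4-dienoic acid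
Product: 2 (2E,4E)-5-[(1S)-1-hydroxy-2,6,6-trimethyl-4-oxocyclohex-2-en-1-yl]-3-methylpenta-2,4-dienoic acid
Conditions: hν (300–350 nm), MeOH, rt, to the photostationary state (about 1:1); chromatography; recovered 1 re-irradiated
Reagents that add atoms: none
Why: the known direct Z/E photoisomerisation of the 2,3-double bond of abscisic acid gives the E geometry needed at C9=C10 and does not touch the stereocentre.

Step 2
Reactants: 2 (2E,4E)-5-[(1S)-1-hydroxy-2,6,6-trimethyl-4-oxocyclohex-2-en-1-yl]-3-methylpenta-2,4-dienoic acid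
Product: 3 (2E,4E)-5-[(1R,2S,6S)-2-hydroxy-1,3,3-trimethyl-5-oxo-7-oxabicyclo[4.1.0]heptan-2-yl]-3-methylpenta-2,4-dienoic acid (epoxide cis to the tertiary OH)
Conditions: 30% H2O2, NaOH (2.2 equiv), MeOH/H2O, 0 °C to rt; then aq. HCl to pH 3
Reagents that add atoms: hydrogen peroxide, OO
Why: Weitz–Scheffer nucleophilic epoxidation (as for isophorone) attacks only the ring enone, because the dienoic acid is a carboxylate; hydroperoxide is delivered syn to the γ-hydroxyl and anti to the dienyl chain, which sets C5–O cis to 6-OH.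

Step 3
Reactants: 3 (2E,4E)-5-[(1R,2S,6S)-2-hydroxy-1,3,3-trimethyl-5-oxo-7-oxabicyclo[4.1.0]heptan-2-yl]-3-methylpenta-2,4-dienoic acid
Product: 4 (2E,4E)-5-[(1S,2R)-1,2-dihydroxy-2,6,6-trimethyl-4-oxocyclohexyl]-3-methylpenta-2,4-dienoic acid
Conditions: SmI2 (2.5 equiv), THF/MeOH, −90 °C
Reagents that add atoms: none
Why: SmI2 reductive opening of an α,β-epoxy ketone cleaves only the Cα–O bond to give the β-hydroxy ketone with C5 untouched, and the low temperature avoids retro-aldol cleavage and reduction of the dienoic acid.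

Step 4
Reactants: 4 (2E,4E)-5-[(1S,2R)-1,2-dihydroxy-2,6,6-trimethyl-4-oxocyclohexyl]-3-methylpenta-2,4-dienoic acid
Product: 5 (2E,4E)-5-[(1S,2R,4S)-1,2,4-trihydroxy-2,6,6-trimethylcyclohexyl]-3-methylpenta-2,4-dienoic acid
Conditions: Me4NBH(OAc)3 (5 equiv), MeCN/AcOH, −20 °C to rt
Reagents that add atoms: none
Why: Evans–Saksena hydroxyl-directed reduction: the 5-OH binds boron and delivers hydride to the same face of the C3 ketone, giving the 1,3-anti diol (3S), which an undirected hydride would not give because that face is flanked by two axial groups.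

Step 5
Reactants: 5 (2E,4E)-5-[(1S,2R,4S)-1,2,4-trihydroxy-2,6,6-trimethylcyclohexyl]-3-methylpenta-2,4-dienoic acid
Product: 6 (1S,2R,4S)-1-[(1E,3E)-5-hydroxy-3-methylpenta-1,3-dien-1-yl]-2,6,6-trimethylcyclohexane-1,2,4-triol
Conditions: LiAlH4 (4 equiv), THF, 0 °C to rt; H2O work-up
Reagents that add atoms: none
Why: LiAlH4 reduction of a 2,4-dienoic acid to the dienol (as sorbic acid to sorbyl alcohol); no stereocentre is involved.

Step 6
Reactants: 6 (1S,2R,4S)-1-[(1E,3E)-5-hydroxy-3-methylpenta-1,3-dien-1-yl]-2,6,6-trimethylcyclohexane-1,2,4-triol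
Product: 8 [(2E,4E)-3-methyl-5-[(1S,2R,4S)-1,2,4-trihydroxy-2,6,6-trimethylcyclohexyl]penta-2,4-dien-1-yl]triphenylphosphonium chloride, via allylic chloride 7 (not isolated)
Conditions: NCS (1.1 equiv), Me2S, CH2Cl2, −20 to 0 °C; then PPh3, MeCN, 40 °C; precipitation with Et2O
Reagents that add atoms: N-chlorosuccinimide, ClN1C(=O)CCC1=O; triphenylphosphine, c1ccc(cc1)P(c1ccccc1)c1ccccc1
Why: Corey–Kim chlorination converts only the primary allylic alcohol (the secondary and tertiary hydroxyls do not react) under non-acidic conditions that spare the tertiary allylic 6-OH, and SN2 quaternisation with PPh3 gives the Wittig salt.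

Step 7
Reactants: 8 [(2E,4E)-3-methyl-5-[(1S,2R,4S)-1,2,4-trihydroxy-2,6,6-trimethylcyclohexyl]penta-2,4-dien-1-yl]triphenylphosphonium chloride
Product: 10 [(2E)-3-[(2R,6S,7aR)-6-hydroxy-4,4,7a-trimethyl-2,4,5,6,7,7a-hexahydro-1-benzofuran-2-yl]but-2-en-1-yl]triphenylphosphonium chloride, via hydroxy selenide 9 (not isolated)
Conditions: (PhSe)2 (10 mol %), Et4NCl, MeCN, graphite anode, Pt cathode, divided cell, 1 mA cm−2 (0.3 F mol−1), 0 °C to rt
Reagents that add atoms: none
Why: Proposed new method: anodically generated PhSeCl (from (PhSe)2 and chloride) acts as a catalytic selenium π-acid that adds to C7=C8 while the tertiary 5-OH closes onto C8 from the opposite face (anti 5-endo selenoetherification, giving 9 and HCl); HCl then protonates the tertiary 6-OH, which leaves with help from the antiperiplanar C7–Se bond, and chloride removes PhSe+ from the seleniranium ion to release the C6=C7 alkene, water and PhSeCl; anti addition followed by anti elimination is a net syn SN2′ displacement, so the bought configuration at C6 is relayed to C8 (R), while the diastereomeric adduct with Se syn to 6-OH cannot eliminate and reverts; the cationic phosphonium group disfavours a free C8 carbocation and so protects the new doubly allylic ether from epimerisation; the anode regenerates the selenium electrophile that is lost by disproportionation in the water released; the closest known reactions are 5-endo selenoetherification of homoallylic alcohols, the acid-promoted β-hydroxy selenide to alkene elimination, halide-mediated anodic oxyselenenylation–deselenenylation, and PdCl2(MeCN)2- or Ph3PAuCl/AgOTf-catalysed dehydrative cyclisation of monoallylic diols with 1,3-chirality transfer.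

Step 8
Reactants: 8 [(2E,4E)-3-methyl-5-[(1S,2R,4S)-1,2,4-trihydroxy-2,6,6-trimethylcyclohexyl]penta-2,4-dien-1-yl]triphenylphosphonium chloride; 11 (2E,4E,6E)-2,7-dimethylocta-2,4,6-trienedial (3 equiv)
Product: 13 (2E,4E,6E,8E,10E,12E)-2,7,11-trimethyl-13-[(1S,2R,4S)-1,2,4-trihydroxy-2,6,6-trimethylcyclohexyl]trideca-2,4,6,8,10,12-hexaenal, via ylide 12 (not isolated)
Conditions: NaOMe (1.05 equiv), MeOH/CH2Cl2, −10 °C to rt; then heptane/EtOAc, 80 °C (Z to E); excess 11 recovered
Reagents that add atoms: none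
Why: Wittig olefination of the allylic ylide with an excess of the dialdehyde gives the mono-adduct, and the new C11=C12 bond is equilibrated to E by heating; the free hydroxyls are tolerated and no stereocentre is involved.

Step 9
Reactants: 13 (2E,4E,6E,8E,10E,12E)-2,7,11-trimethyl-13-[(1S,2R,4S)-1,2,4-trihydroxy-2,6,6-trimethylcyclohexyl]trideca-2,4,6,8,10,12-hexaenal; 10 [(2E)-3-[(2R,6S,7aR)-6-hydroxy-4,4,7a-trimethyl-2,4,5,6,7,7a-hexahydro-1-benzofuran-2-yl]but-2-en-1-yl]triphenylphosphonium chloride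
Product: 15 (3S,5R,6S,3′S,5′R,8′R)-5′,8′-epoxy-5,6,5′,8′-tetrahydro-β,β-carotene-3,5,6,3′-tetrol (CNP0210286.4), via ylide 14 (not isolated)
Conditions: 1,2-epoxybutane, EtOH, 70 °C; then heptane/EtOAc, 80 °C (Z to E); crystallisation
Reagents that add atoms: none
Why: Wittig olefination under the neutral epoxide protocol (chloride opens the epoxide to give a low steady concentration of alkoxide base) forms C11′=C12′, which is equilibrated to E by heating; without acid, C8′ and the 5,6-diol are not disturbed.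

## Compound list

1 | (S)-(+)-abscisic acid, (2Z,4E)-5-[(1S)-1-hydroxy-2,6,6-trimethyl-4-oxocyclohex-2-en-1-yl]-3-methylpenta-2,4-dienoic acid | OC(=O)/C=C(C)\C=C\[C@]1(O)C(C)(C)CC(=O)C=C1C | starting material
2 | (2E,4E)-5-[(1S)-1-hydroxy-2,6,6-trimethyl-4-oxocyclohex-2-en-1-yl]-3-methylpenta-2,4-dienoic acid | OC(=O)/C=C(C)/C=C/[C@]1(O)C(C)(C)CC(=O)C=C1C | intermediate
3 | (2E,4E)-5-[(1R,2S,6S)-2-hydroxy-1,3,3-trimethyl-5-oxo-7-oxabicyclo[4.1.0]heptan-2-yl]-3-methylpenta-2,4-dienoic acid | OC(=O)/C=C(C)/C=C/[C@]1(O)C(C)(C)CC(=O)[C@H]2O[C@@]12C | intermediate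
4 | (2E,4E)-5-[(1S,2R)-1,2-dihydroxy-2,6,6-trimethyl-4-oxocyclohexyl]-3-methylpenta-2,4-dienoic acid | OC(=O)/C=C(C)/C=C/[C@]1(O)C(C)(C)CC(=O)C[C@@]1(C)O | intermediate
5 | (2E,4E)-5-[(1S,2R,4S)-1,2,4-trihydroxy-2,6,6-trimethylcyclohexyl]-3-methylpenta-2,4-dienoic acid | OC(=O)/C=C(C)/C=C/[C@]1(O)C(C)(C)C[C@H](O)C[C@@]1(C)O | intermediate
6 | (1S,2R,4S)-1-[(1E,3E)-5-hydroxy-3-methylpenta-1,3-dien-1-yl]-2,6,6-trimethylcyclohexane-1,2,4-triol | OC/C=C(C)/C=C/[C@]1(O)C(C)(C)C[C@H](O)C[C@@]1(C)O | intermediate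
7 | (1S,2R,4S)-1-[(1E,3E)-5-chloro-3-methylpenta-1,3-dien-1-yl]-2,6,6-trimethylcyclohexane-1,2,4-triol | ClC/C=C(C)/C=C/[C@]1(O)C(C)(C)C[C@H](O)C[C@@]1(C)O | intermediate (not isolated)
8 | [(2E,4E)-3-methyl-5-[(1S,2R,4S)-1,2,4-trihydroxy-2,6,6-trimethylcyclohexyl]penta-2,4-dien-1-yl]triphenylphosphonium chloride | [Cl-].c1ccccc1[P+](c1ccccc1)(c1ccccc1)C/C=C(C)/C=C/[C@]1(O)C(C)(C)C[C@H](O)C[C@@]1(C)O | intermediate
9 | [(2E)-3-[(2S,3S,3aS,6S,7aR)-3a,6-dihydroxy-4,4,7a-trimethyl-3-(phenylselanyl)octahydro-1-benzofuran-2-yl]but-2-en-1-yl]triphenylphosphonium chloride | [Cl-].c1ccccc1[P+](c1ccccc1)(c1ccccc1)C/C=C(\C)[C@H]1[C@H]([Se]c3ccccc3)[C@]2(O)C(C)(C)C[C@H](O)C[C@@]2(C)O1 | intermediate (not isolated)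
10 | [(2E)-3-[(2R,6S,7aR)-6-hydroxy-4,4,7a-trimethyl-2,4,5,6,7,7a-hexahydro-1-benzofuran-2-yl]but-2-en-1-yl]triphenylphosphonium chloride | [Cl-].c1ccccc1[P+](c1ccccc1)(c1ccccc1)C/C=C(\C)[C@H]1C=C2C(C)(C)C[C@H](O)C[C@@]2(C)O1 | intermediate
11 | (2E,4E,6E)-2,7-dimethylocta-2,4,6-trienedial | O=C/C(C)=C/C=C/C=C(C)/C=O | starting material
12 | ylide of 8, [(2E,4E)-3-methyl-5-[(1S,2R,4S)-1,2,4-trihydroxy-2,6,6-trimethylcyclohexyl]penta-2,4-dien-1-ylidene]triphenylphosphorane | c1ccccc1[P+](c1ccccc1)(c1ccccc1)[CH-]/C=C(C)/C=C/[C@]1(O)C(C)(C)C[C@H](O)C[C@@]1(C)O | intermediate (not isolated)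
13 | (2E,4E,6E,8E,10E,12E)-2,7,11-trimethyl-13-[(1S,2R,4S)-1,2,4-trihydroxy-2,6,6-trimethylcyclohexyl]trideca-2,4,6,8,10,12-hexaenal | O=C/C(C)=C/C=C/C=C(C)/C=C/C=C(C)/C=C/[C@]1(O)C(C)(C)C[C@H](O)C[C@@]1(C)O | intermediate
14 | ylide of 10, [(2E)-3-[(2R,6S,7aR)-6-hydroxy-4,4,7a-trimethyl-2,4,5,6,7,7a-hexahydro-1-benzofuran-2-yl]but-2-en-1-ylidene]triphenylphosphorane | c1ccccc1[P+](c1ccccc1)(c1ccccc1)[CH-]/C=C(\C)[C@H]1C=C2C(C)(C)C[C@H](O)C[C@@]2(C)O1 | intermediate (not isolated)
15 | (3S,5R,6S,3′S,5′R,8′R)-5′,8′-epoxy-5,6,5′,8′-tetrahydro-β,β-carotene-3,5,6,3′-tetrol | CC(/C=C/C=C(C)/C=C/[C@]1(O)C(C)(C)C[C@H](O)C[C@@]1(C)O)=C\C=C\C=C(C)\C=C\C=C(/C)[C@H]1C=C2C(C)(C)C[C@H](O)C[C@@]2(C)O1 | target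

## Step count and risks

Total step count: 9. Longest linear sequence: 8 (steps 1–6, then 7 or 8, then 9).

Steps most likely to fail:

1. Step 7, the proposed new ring closure. The 5-endo closure must pass through a strained trans-fused adduct, and chloride adducts or oxidative deselenenylation at the anode may compete. The fallback uses known chemistry and makes the furanoid ring last. It sets out from 13 and 8: aldehyde 13 is olefinated with a second equivalent of ylide 12 (from 8, NaOMe, MeOH/CH2Cl2, then heating) to give the symmetrical (3S,5R,6S,3′S,5′R,6′S)-5,6,5′,6′-tetrahydro-β,β-carotene-3,5,6,3′,5′,6′-hexol F1. Brief treatment with a trace of HCl in CHCl3 at 0 °C is the classical acid-induced ionisation of a tertiary allylic carotenoid hydroxyl with furanoid-oxide formation. Stopped at low conversion, it converts one end group to the 5,8-epoxide. Compound 15 is separated by HPLC from its 8′S epimer, the bis-furanoid and recovered F1, so the fallback comes back to the route at 15. In this fallback C8′ is not controlled and the yield is statistical.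

2. Step 9, the Wittig reaction of the furanoid ylide. Ylide 14 may open the dihydrofuran by vinylogous β-elimination before it finds the slow-reacting C25 polyenal. The fallback reverses the order of the two olefinations and sets out from 10 and 11: ylide 14 is generated with 1,2-epoxybutane in the presence of a threefold excess of the small, highly electrophilic dialdehyde 11 and is trapped at once. This gives (2E,4E,6E,8E,10E)-11-[(2R,6S,7aR)-6-hydroxy-4,4,7a-trimethyl-2,4,5,6,7,7a-hexahydro-1-benzofuran-2-yl]-2,7-dimethyldodeca-2,4,6,8,10-pentaenal F2. The robust triol ylide 12 (from 8, NaOMe) is then added to F2 and the product is heated for Z to E equilibration, coming back to the route at 15.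

3. Step 2, the epoxidation. The β,β-disubstituted enone next to a quaternary carbon may react slowly or with poor facial selectivity. The fallback replaces epoxidation and reductive opening by conjugate borylation and oxidation and sets out from 2: CuCl (5 mol %), NaOtBu, bis[2-(diphenylphosphino)phenyl] ether, B2pin2 and MeOH in THF add boron to C5 anti to the dienyl chain, cis to the hydroxyl. This gives (2E,4E)-5-[(1R,2S)-1-hydroxy-2,6,6-trimethyl-4-oxo-2-(4,4,5,5-tetramethyl-1,3,2-dioxaborolan-2-yl)cyclohexyl]-3-methylpenta-2,4-dienoic acid F3. Oxidation with NaBO3·4H2O in THF/H2O proceeds with retention and gives the β-hydroxy ketone, coming back to the route at 4 and skipping 3.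

Further compounds
F1 | step 7 | (3S,5R,6S,3′S,5′R,6′S)-5,6,5′,6′-tetrahydro-β,β-carotene-3,5,6,3′,5′,6′-hexol | CC(/C=C/C=C(C)/C=C/[C@]1(O)C(C)(C)C[C@H](O)C[C@@]1(C)O)=C\C=C\C=C(C)\C=C\C=C(C)\C=C\[C@]1(O)C(C)(C)C[C@H](O)C[C@@]1(C)O
F2 | step 9 | (2E,4E,6E,8E,10E)-11-[(2R,6S,7aR)-6-hydroxy-4,4,7a-trimethyl-2,4,5,6,7,7a-hexahydro-1-benzofuran-2-yl]-2,7-dimethyldodeca-2,4,6,8,10-pentaenal | O=C/C(C)=C/C=C/C=C(C)/C=C/C=C(\C)[C@H]1C=C2C(C)(C)C[C@H](O)C[C@@]2(C)O1
F3 | step 2 | (2E,4E)-5-[(1R,2S)-1-hydroxy-2,6,6-trimethyl-4-oxo-2-(4,4,5,5-tetramethyl-1,3,2-dioxaborolan-2-yl)cyclohexyl]-3-methylpenta-2,4-dienoic acid | OC(=O)/C=C(C)/C=C/[C@]1(O)C(C)(C)CC(=O)C[C@@]1(C)B1OC(C)(C)C(C)(C)O1
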